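all flasks: substrate 0.050 M
- maple: first nucleophile 0.030 M; second nucleophile 0.0525 M (fed, over 40 h); protic impurity 0.0075 M; temperature 5 °C; run made earlier
- cedar: first nucleophile 0.030 M; second nucleophile 0.0525 M (fed, over 40 h); protic impurity 0.011 M; temperature 20 °C; run made earlier
- ash: first nucleophile 0.030 M; second nucleophile 0.079 M (fed, over 40 h); protic impurity 0.015 M; temperature 5 °C; run made earlier
- dawn: first nucleophile 0.0300 M; second nucleophile 0.0525 M (fed, over 40 h); protic impurity 0.0150 M; at 10 °C until 12 h, from then on at 30 °C; time 40 h
- summer: first nucleophile 0.0300 M; second nucleophile 0.0525 M (fed, over 60 h); protic impurity 0.0150 M; at 10 °C throughout; time 12 h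

| run | time / h | target / % | substrate / % |
|---|---|---|---|
| maple | 8.00 | 3.7 | 95.5 |
| maple | 15.0 | 7.2 | 91.5 |
| maple | 25.0 | 10.3 | 86.0 |
| maple | 30.0 | 12.3 | 83.6 |
| maple | 40.0 | 15.0 | 78.1 |
| maple | 50.0 | 16.2 | 73.0 |
| cedar | 5.00 | 18.9 | 80.3 |
| cedar | 10.0 | 31.1 | 64.4 |
| cedar | 15.0 | 40.9 | 51.9 |
| cedar | 20.0 | 45.5 | 42.2 |
| cedar | 25.0 | 50.4 | 32.9 |
| cedar | 30.0 | 52.7 | 27.3 |
| ash | 4.00 | 1.7 | 97.7 |
| ash | 8.00 | 4.9 | 95.5 |
| ash | 15.0 | 6.9 | 91.0 |
| ash | 25.0 | 10.3 | 86.1 |
| ash | 50.0 | 15.2 | 72.6 |

(standard deviation of a reading: 0.5 percentage points)

- percentages count the whole charge, also what has not yet gone in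
- a reading or a percentage of target counts all its forms, free or not

- the flask that ends with the higher amount of target, in percent of the substrate charged, or "neither" when 2 percentage points or less lies between them (dawn / summer / neither)
- final target, as a percentage of the substrate charged, in dawn
- final target, as a percentage of the substrate charged, in summer

If the substrate went at a pace of its own, I reasoned, then maple and ash should lose it about alike despite their different feed and impurity, and at 50.0 h they held 73.0% and 72.6% of it. So I treated its loss as first order, the rate-limiting step of the flask. I read one constant from maple at 5 °C and one from cedar at 20 °C, and as a rough step of my own I spaced their logarithms evenly over temperature: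

constant at 5 °C: 0.00629 h⁻¹
constant at 20 °C: 0.0433 h⁻¹
constant at 10 °C: 0.0120 h⁻¹
constant at 30 °C: 0.156 h⁻¹

Then I ordered the steps, fastest first. Capture of what the substrate became came first: in cedar at 5.00 h the readings of target and substrate left 0.8 percentage points of the charge for anything else. Next came the substrate's life at 30 °C, 6.41 h, which is shorter than dawn's 28.0 h at that temperature. After that came its life at 10 °C, 83.3 h, which is longer than its life at 30 °C and longer than summer's 12 h.

For summer the clock came to 0.144. This clock, the rate constant times the time summed over a flask's history, gives the fraction ionised as one minus exp(−clock). That fraction was my first answer for target. I then went round again, multiplying it by the share of lost substrate that cedar had turned into target, and holding the product against the cap set by the first nucleophile as limiting reagent, 60.0% of the charge.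

summer: ionised 13.4%; share 87.4%, read from cedar at 10.0 h (dose 25.0%, summer's 20.0%); target 11.7%
dawn: clock 4.53; ionised 98.9%; share 72.5%, read from cedar at 30.0 h; product 71.7%, above the cap, so target 60.0%

The forecast, grounded on “Substrate loss is first order and ignores both nucleophiles and the impurity”, gave dawn 57% (51% to 60%) and summer 13% (11.3% to 14.5%), with dawn ahead. My two figures differ from these, but the order is the same.

Dawn gave 59.8% and summer 12.1%, so dawn ended higher.

    substrate → intermediate (k = 0.0122 h⁻¹, Ea = 88.0 kJ mol⁻¹)
    first nucleophile + intermediate → target (k = 95.0 M⁻¹ h⁻¹, Ea = 66.0 kJ mol⁻¹)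
    second nucleophile + intermediate → other capture product (k = 55.2 M⁻¹ h⁻¹, Ea = 55.0 kJ mol⁻¹)
    second nucleophile + protic impurity → quenched reagent (k = 2.56 M⁻¹ h⁻¹, Ea = 69.0 kJ mol⁻¹)
    crystals ⇌ target, rate k5*(cs5 - [target]) while solid is left; crystals form when [target] > cs5 (solubility = 25.0 mM, k = 0.812 h⁻¹)
    (constants at 10 °C)

Summer's substrate stood at 86.4% after 12.0 h, and the clock had left 86.6%. The neighbouring flask was summer run at 25 °C for the same 12 h. Its clock grew to 0.987, which reckons 62.7% ionised. With the share I used for summer that makes 54.8%, below the cap. That flask held 38.3% of its substrate at the end, and its target stood at 54.2%.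

(The earlier runs and the new flask are calculated with made-up constants; scatter was added.)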